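If the solid reagent dissolves wholly into partner and the whole charge of second substrate takes one partner each, the starting material can pass into target and over-reaction product up to the room, the solid reagent charge less the second substrate charge, divided by the starting material charge, 45.0%. The solid reagent is the limiting reagent, its charge being smaller than the other two charges together.

| flask | starting material | second substrate | solid reagent | temperature | remark | time |
|---|---|---|---|---|---|---|
| maple | 0.034 M | 0.017 M | 0.0323 M | 20 °C | run made earlier |  |
| cedar | 0.034 M | 0.017 M | 0.045 M | 31 °C | run made earlier |  |
| alder | 0.034 M | 0.017 M | 0.071 M | 20 °C | run made earlier |  |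
| larch | 0.017 M | 0.017 M | 0.0323 M | 31 °C | run made earlier |  |
| west | 0.034 M | 0.0170 M | 0.0323 M |  | everything together at the start at −15 °C, warmed to 25 °C at 6.0 h | 8.0 h |
| north-west | 0.034 M (fed, over 6.0 h) | 0.0170 M | 0.0323 M |  | the addition at −15 °C, then warmed to 25 °C; the feed brings no volume worth counting | 8.0 h |
| north-east | 0.034 M | 0.0170 M | 0.0323 M | 25 °C | everything together at the start | 8.0 h |
| south-west | 0.034 M (in portions, 3, over 6.0 h) | 0.0170 M | 0.0323 M | 25 °C | first portion at the start, last at 6.0 h | 8.0 h |
| north | 0.034 M (fed, over 6.0 h) | 0.0170 M | 0.0323 M | 25 °C | all else is in the flask from the start; the feed brings no volume worth counting | 8.0 h |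

- maple (time / h: over-reaction product / %, target / %): 1.00: 2.5, 12.6; 2.50: 12.3, 21.1; 3.00: 16.1, 20.5; 5.00: 27.6, 10.3; 6.00: 30.8, 8.1; 8.00: 35.9, 5.3
- cedar (time / h: over-reaction product / %, target / %): 0.667: 4.5, 6.8; 1.33: 12.4, 8.1; 2.00: 23.0, 9.4; 3.00: 40.4, 10.0; 4.00: 58.2, 8.5; 5.00: 68.4, 4.3
- alder (time / h: over-reaction product / %, target / %): 0.667: 1.2, 9.2; 1.33: 4.6, 15.3; 2.00: 8.5, 19.0; 3.00: 16.8, 22.0; 4.00: 25.4, 24.3; 5.00: 34.7, 25.4
- larch (time / h: over-reaction product / %, target / %): 0.417: 2.5, 6.5; 1.33: 15.8, 9.6; 2.00: 28.4, 11.4; 3.00: 49.9, 10.4; 5.00: 69.4, 3.2

(readings scatter by 0.3 percentage points)

- the flask that comes out highest in amount of over-reaction product, in percent of the starting material charged, or "all alike" when all lie within 1.5 percentage points (west / north-west / north-east / south-west / north / all alike)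
- over-reaction product at the end, in percent of the starting material charged, west
- over-reaction product at the end, in percent of the starting material charged, north-west
- over-reaction product at the end, in percent of the starting material charged, north-east
- over-reaction product at the end, in percent of the starting material charged, south-west
- over-reaction product at the end, in percent of the starting material charged, north

- given per volume of solution although it is solid: solid reagent
- the numbers in the tables scatter with a standard deviation of 0.3 percentage points
- on the list of suspects stand: starting material + partner <-> target; second substrate + partner -> second product; target -> over-reaction product; solid reagent <-> partner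
- at the start none of the solid reagent is in solution

West, north-west, north-east, south-west and north carry the same charges, so they have the same room, and two of us disagreed over what that means at the end.

I held that each flask ends near the room. Maple, a run with the same room, shows target and over-reaction product together at 41.2% by its last reading. To find how fast target goes on, I replaced its falling curve by the mean of two readings. In maple at 20 °C that reads as 0.381 h⁻¹, a half-life of 1.82 h. In cedar at 31 °C it reads as 1.92 h⁻¹, a half-life of 0.360 h. West's warm stretch of 2.00 h is longer than the half-life even at the cooler of these, and on that ground I expected no two flasks to lie apart by more than 1.5 percentage points.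

The forecast held that the ends differ by “how late target forms”. It put north-east highest at 40%, south-west at 36%, north at 36%, west at 33% and north-west at 26%.

The simulation sides with the forecast: north-east gives 44.0%, south-west 38.0%, north 38.6%, west 30.3% and north-west 29.8%, a gap of 14 points. My view holds for long standing: at 80.0 h north-east gives 46.4% and north-west 46.1%, which lie closer together than 1.5 points, so a gap like the forecast's 14 points no longer stands at that time.

    starting material + partner ⇌ target (K = 50.0 L mol⁻¹, k = 260 L mol⁻¹ h⁻¹, Ea = 44.0 kJ mol⁻¹, ΔH = −5.00 kJ mol⁻¹)
    second substrate + partner → second product (k = 170 L mol⁻¹ h⁻¹, Ea = 62.0 kJ mol⁻¹)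
    target → over-reaction product (k = 0.760 h⁻¹, Ea = 104 kJ mol⁻¹)
    solid reagent ⇌ partner, rate k4*(cs4 - [partner]) while solid is left; crystals form when [partner] > cs4 (solubility = 23.0 mM, k = 0.640 h⁻¹)
    (constants at 25 °C)

In north-east at 8.00 h, target is made at 0.458 of the rate at which it is used up, each step taken net. Over-reaction product 44.0% and target 1.27% together stand at 45.3%, against a room of 45.0%, with 3.41% of the second substrate's charge still there. A neighbour of north-east with 0.0068 M of second substrate has a room of 75.0%. That neighbour gives 64.9% over-reaction product and 3.34% target, with 0.00230 M of partner still in solution.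

The numbers in the tables were generated by integration for an exercise.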